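**Plan**
Numbering: oxane O1, C2 (bears ring A, the 3,4-dihydroxy-5-methoxyphenyl group), C3, C4 (OH), C5, C6 (bears CH2CH2–ring B, the 4-hydroxyphenyl group). The SMILES reads (2S,4R,6S), so all three ring substituents are cis and equatorial.
Retrosynthesis: after the four O-acyl bonds, one Prins disconnection cuts O1–C2, C2–C3 and C4–O together. This gives a ring A benzaldehyde (C2) and an (S)-homoallylic alcohol (C3–C6, O1, ring B). The alcohol is cut at C5–C6 (allyl + 3-arylpropanal), and that aldehyde at the ring B–CH2 bond.
Enabling feature: C2 is benzylic to ring A and bonded to O1, so it is a latent aldehyde carbon. The hydroxyl sits on C4, the atom that turns cationic when a C3=C4 alkene attacks an O1=C2 oxocarbenium ion, and the 2,4,6-all-equatorial pattern is the native outcome of that chair closure.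
Forward: rings A and B are bought. The chain is joined by Heck arylation (step 2), allylation (step 3) and the Prins union (step 4), which closes the oxane as the last ring; one methanolysis (step 5) ends the route.
Stereochemistry: C6 comes from the (R)-BINOL/Ti(OiPr)4-catalysed allylation; C2 and C4 are relayed from C6 in the Prins chair.
Helpers: the three phenols travel as acetates, which damp the donor power of ring A during the cationic step and leave together with the C4 trifluoroacetate.

Key step: step 4

**Step 1**
Reactants: 1 3,4-dihydroxy-5-methoxybenzaldehyde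
Product: 2 5-formyl-3-methoxybenzene-1,2-diyl diacetate
Conditions: Ac2O (2.5 equiv), pyridine, DMAP (cat.), CH2Cl2, 0 °C to rt
Reagents that add atoms: acetic anhydride, CC(=O)OC(C)=O
Why: DMAP-catalysed O-acetylation of both phenols turns the strongly donating catechol oxygens into weak donors, as the Prins step requires, and no stereocentre is involved.

**Step 2**
Reactants: 3 4-iodophenyl acetate; 4 prop-2-en-1-ol
Product: 5 4-(3-oxopropyl)phenyl acetate
Conditions: Pd(OAc)2 (3 mol %), Bu4NCl (1 equiv), NaHCO3 (2.5 equiv), DMF, 45 °C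
Reagents that add atoms: none
Why: In this Heck reaction under Jeffery conditions, zerovalent palladium formed in the flask inserts into the carbon–iodine bond, the aryl group adds to the terminal alkene carbon of 4, and beta-hydride elimination toward the carbinol carbon gives an enol that tautomerises to aldehyde 5, while the mild solid base should leave the aryl acetate intact.

**Step 3**
Reactants: 5 4-(3-oxopropyl)phenyl acetate; 6 allyltributylstannane
Product: 7 4-[(3S)-3-hydroxyhex-5-en-1-yl]phenyl acetate
Conditions: (R)-BINOL (10 mol %), Ti(OiPr)4 (10 mol %), 4 Å MS, CH2Cl2, −20 °C; aq. NaHCO3 work-up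
Reagents that add atoms: none
Why: In this Keck asymmetric allylation the (R)-BINOL titanium Lewis acid activates the aldehyde and steers the stannane to its Re face, which sets the future C6 as (S), and the neutral, cold conditions should tolerate the aryl ester.

**Step 4**
Reactants: 2 5-formyl-3-methoxybenzene-1,2-diyl diacetate; 7 4-[(3S)-3-hydroxyhex-5-en-1-yl]phenyl acetate
Product: 10 (2S,4R,6S)-2-[3,4-bis(acetyloxy)-5-methoxyphenyl]-6-{2-[4-(acetyloxy)phenyl]ethyl}oxan-4-yl trifluoroacetate, via E-oxocarbenium trifluoroacetate 8 (not isolated), via oxan-4-yl cation 9 (not isolated)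
Conditions: 2 (1.2 equiv), CF3CO2H (20 equiv), CH2Cl2, 0 °C to rt; aq. NaHCO3 wash, taken on crude
Reagents that add atoms: trifluoroacetic acid, OC(=O)C(F)(F)F
Why: TFA condenses 2 with the hydroxyl of 7 (hemiacetal, loss of water) to the E-oxocarbenium ion 8, the terminal alkene carbon C3 attacks C2 to give the secondary oxan-4-yl cation 9, and trifluoroacetate captures C4, so that O1–C2, C2–C3 and C4–O are all made in one operation. The closest known reaction type is the TFA-mediated Prins cyclisation of homoallylic alcohols with aliphatic or aromatic aldehydes to all-cis 2,6-disubstituted oxan-4-yl trifluoroacetates. The oxane closes in a 6-endo-trig cation–olefin mode through a chair transition state. C2 is controlled by C6, because with the E-oxocarbenium geometry the arylethyl chain on C6 and ring A on C2 both sit equatorial in the chair, which makes H2 and H6 cis and turns (6S) into (2S); C4 is controlled by the ring itself, since cation 9 is stabilised by overlap with the O1 lone pair through the ring bonds and is open to the nucleophile along the equatorial trajectory, which gives (4R). The step needs retention of configuration at C6 and no exchange of side chains, both threatened by reversible 2-oxonia-Cope rearrangement; placing ring A on the aldehyde carbon keeps the aryl-conjugated ion 8 the favoured oxocarbenium isomer and leaves C6 non-benzylic and unable to ionise, while the acetates make 8 electrophilic enough to cyclise fast at low temperature and keep the benzylic C2–O1 bond of 10 from ionising in the acid. Friedel–Crafts capture by ring B is not expected, because it would need a seven-membered closure at a position meta to the deactivated acetoxy group.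

**Step 5**
Reactants: 10 (2S,4R,6S)-2-[3,4-bis(acetyloxy)-5-methoxyphenyl]-6-{2-[4-(acetyloxy)phenyl]ethyl}oxan-4-yl trifluoroacetate
Product: 11 (2S,4R,6S)-2-(3,4-dihydroxy-5-methoxyphenyl)-6-[2-(4-hydroxyphenyl)ethyl]oxan-4-ol
Conditions: K2CO3 (0.3 equiv), degassed MeOH, Ar, 0 °C to rt; acidic ion-exchange resin (H+ form), filter, evaporate
Reagents that add atoms: none
Why: In this Zemplén-type transesterification methoxide cleaves the activated trifluoroacetate and the three aryl acetates by acyl–oxygen fission, so the C4–O bond and all stereocentres stay untouched, the by-products are volatile, and exclusion of oxygen protects the liberated catechol.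

**Compound list**
1 | 3,4-dihydroxy-5-methoxybenzaldehyde | COc1cc(C=O)cc(O)c1O | starting material
2 | 5-formyl-3-methoxybenzene-1,2-diyl diacetate | COc1cc(C=O)cc(OC(C)=O)c1OC(C)=O | intermediate
3 | 4-iodophenyl acetate | CC(=O)Oc1ccc(I)cc1 | starting material
4 | prop-2-en-1-ol | C=CCO | starting material
5 | 4-(3-oxopropyl)phenyl acetate | CC(=O)Oc1ccc(CCC=O)cc1 | intermediate
6 | allyltributylstannane | C=CC[Sn](CCCC)(CCCC)CCCC | starting material
7 | 4-[(3S)-3-hydroxyhex-5-en-1-yl]phenyl acetate | C=CC[C@H](CCc1ccc(OC(C)=O)cc1)O | intermediate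
8 | E-oxocarbenium ion from 2 and 7, trifluoroacetate salt (not isolated) | C=CC[C@H](CCc1ccc(OC(C)=O)cc1)/[O+]=C/c1cc(OC)c(OC(C)=O)c(OC(C)=O)c1.[O-]C(=O)C(F)(F)F | intermediate
9 | 2,6-cis-disubstituted oxan-4-yl cation, trifluoroacetate salt, C2 and C6 arranged as in 10 (not isolated) | COc1cc([C@@H]2C[CH+]C[C@H](CCc3ccc(OC(C)=O)cc3)O2)cc(OC(C)=O)c1OC(C)=O.[O-]C(=O)C(F)(F)F | intermediate
10 | (2S,4R,6S)-2-[3,4-bis(acetyloxy)-5-methoxyphenyl]-6-{2-[4-(acetyloxy)phenyl]ethyl}oxan-4-yl trifluoroacetate | COc1cc([C@@H]2C[C@H](OC(=O)C(F)(F)F)C[C@H](CCc3ccc(OC(C)=O)cc3)O2)cc(OC(C)=O)c1OC(C)=O | intermediate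
11 | (2S,4R,6S)-2-(3,4-dihydroxy-5-methoxyphenyl)-6-[2-(4-hydroxyphenyl)ethyl]oxan-4-ol | COc1cc([C@@H]2C[C@H](O)C[C@H](CCc3ccc(O)cc3)O2)cc(O)c1O | target

Total step count: 5. Longest linear sequence: 4 steps (steps 2, 3, 4, 5).

**Steps most likely to fail**

**Risk 1, step 4.**
- What may go wrong: reversible 2-oxonia-Cope rearrangement, followed by hydrolysis of the rearranged ion, could erode the enantiopurity and exchange the side chains. Capture of the cation by the weakly nucleophilic trifluoroacetate could also be slow.
- Fallback: it sets out from 5 and 2 and comes back at 11. It replaces external oxygen capture by an internal allylsilane terminator (pyran annulation).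
- Aldehyde 5 is allylated with the step 3 catalyst and tributyl[2-(trimethylsilylmethyl)allyl]stannane to give 4-{(3S)-3-hydroxy-5-[(trimethylsilyl)methyl]hex-5-en-1-yl}phenyl acetate F1.
- TMSOTf in Et2O at −78 °C joins F1 with 2 in an intramolecular Sakurai-type closure. Loss of the silyl group quenches the cation irreversibly, giving (2S,6S)-2-[3,4-bis(acetyloxy)-5-methoxyphenyl]-6-{2-[4-(acetyloxy)phenyl]ethyl}-4-methylideneoxane F2.
- Ozonolysis (O3, CH2Cl2, −78 °C, then Me2S) gives the corresponding (2S,6S)-oxan-4-one F3.
- NaBH4 in MeOH/CH2Cl2 at low temperature should add hydride axially to give the all-cis (2S,4R,6S)-oxan-4-ol triacetate F4. The conditions of step 5 then take F4 to 11.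

**Risk 2, step 5.**
- What may go wrong: the liberated catecholate could be oxidised by traces of air. The base could also open the benzylic C2–O1 bond through a para-quinone methide that methanol then captures.
- Fallback: it sets out from 1 and 7 and comes back at 11. It carries ring A as benzyl ethers, so the catechol is released only under neutral, reducing conditions. The price is a more donor-rich aryl group in the cyclisation.
- Compound 1 with BnBr, K2CO3 and DMF gives 3,4-bis(benzyloxy)-5-methoxybenzaldehyde F5.
- The Prins cyclisation of F5 with 7 under the step 4 conditions gives (2S,4R,6S)-6-{2-[4-(acetyloxy)phenyl]ethyl}-2-[3,4-bis(benzyloxy)-5-methoxyphenyl]oxan-4-yl trifluoroacetate F6.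
- K2CO3 in MeOH gives (2S,4R,6S)-2-[3,4-bis(benzyloxy)-5-methoxyphenyl]-6-[2-(4-hydroxyphenyl)ethyl]oxan-4-ol F7.
- A short hydrogenolysis (H2, Pd/C, EtOAc) gives 11.

**Risk 3, step 3.**
- What may go wrong: turnover of the catalyst could be slow, facial selectivity incomplete, or acetyl could transfer from the aryl ester to the tin alkoxide during the long reaction time.
- Fallback: it sets out from 5 and comes back at 7. It changes from catalytic Lewis acid control to stoichiometric reagent control through a closed six-membered boron transition state (Brown allylboration).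
- (+)-B-allyldiisopinocampheylborane, made from (+)-B-methoxydiisopinocampheylborane and allylmagnesium bromide, is used in Et2O at −78 °C. NaOH/H2O2 work-up also cleaves the aryl acetate and gives 4-[(3S)-3-hydroxyhex-5-en-1-yl]phenol F8.
- Chemoselective acetylation of the phenoxide (Ac2O, 1 equiv, aq. NaOH, 0 °C) returns 7.

**Further compounds**
F1 | step 4 | 4-{(3S)-3-hydroxy-5-[(trimethylsilyl)methyl]hex-5-en-1-yl}phenyl acetate | C=C(C[Si](C)(C)C)C[C@H](CCc1ccc(OC(C)=O)cc1)O
F2 | step 4 | (2S,6S)-2-[3,4-bis(acetyloxy)-5-methoxyphenyl]-6-{2-[4-(acetyloxy)phenyl]ethyl}-4-methylideneoxane | COc1cc([C@@H]2CC(=C)C[C@H](CCc3ccc(OC(C)=O)cc3)O2)cc(OC(C)=O)c1OC(C)=O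
F3 | step 4 | (2S,6S)-2-[3,4-bis(acetyloxy)-5-methoxyphenyl]-6-{2-[4-(acetyloxy)phenyl]ethyl}oxan-4-one | COc1cc([C@@H]2CC(=O)C[C@H](CCc3ccc(OC(C)=O)cc3)O2)cc(OC(C)=O)c1OC(C)=O
F4 | step 4 | (2S,4R,6S)-2-[3,4-bis(acetyloxy)-5-methoxyphenyl]-6-{2-[4-(acetyloxy)phenyl]ethyl}oxan-4-ol | COc1cc([C@@H]2C[C@H](O)C[C@H](CCc3ccc(OC(C)=O)cc3)O2)cc(OC(C)=O)c1OC(C)=O
F5 | step 5 | 3,4-bis(benzyloxy)-5-methoxybenzaldehyde | COc1cc(C=O)cc(OCc2ccccc2)c1OCc1ccccc1
F6 | step 5 | (2S,4R,6S)-6-{2-[4-(acetyloxy)phenyl]ethyl}-2-[3,4-bis(benzyloxy)-5-methoxyphenyl]oxan-4-yl trifluoroacetate | COc1cc([C@@H]2C[C@H](OC(=O)C(F)(F)F)C[C@H](CCc3ccc(OC(C)=O)cc3)O2)cc(OCc2ccccc2)c1OCc1ccccc1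
F7 | step 5 | (2S,4R,6S)-2-[3,4-bis(benzyloxy)-5-methoxyphenyl]-6-[2-(4-hydroxyphenyl)ethyl]oxan-4-ol | COc1cc([C@@H]2C[C@H](O)C[C@H](CCc3ccc(O)cc3)O2)cc(OCc2ccccc2)c1OCc1ccccc1
F8 | step 3 | 4-[(3S)-3-hydroxyhex-5-en-1-yl]phenol | C=CC[C@H](CCc1ccc(O)cc1)O
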